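**Retrosynthetic overview**

1. The target is (4R)-8-benzoyl-5,7-dihydroxy-6-(3-methylbut-2-enyl)-4-phenylchroman-2-one. The strategy rests on O1 lying between aromatic C8a and the lactone carbonyl C2: the ring O1–C2–C3–C4–C4a–C8a is the cyclopentanone ring of a 3-phenylindan-1-one (C1, C2, C3, C3a, C7a) with one oxygen inserted into the aryl–carbonyl bond.
2. Late disconnections: the C6–prenyl bond (aromatic Claisen rearrangement of a 5-O-(1,1-dimethylallyl) ether, made from the propargyl ether) and the C8–benzoyl bond (Friedel–Crafts acylation of the dimethyl ether).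
3. Key disconnection: C8a–O1, by Baeyer–Villiger oxidation of (R)-4,6-dimethoxy-3-phenylindan-1-one 5 to lactone 7.
4. Indanone 5 comes from rhodium-catalysed asymmetric intramolecular hydroacylation of aldehyde 4, which sets the only stereocentre; 4 comes from bromination and Suzuki coupling of 3,5-dimethoxybenzaldehyde.
5. Ring order: the five-membered carbocycle is formed in step 3 and expanded to the six-membered lactone in step 4; no further ring is formed.

Key step: step 4

Assumption: (R)-BINAP is written in step 3 on the assumption that it gives the 3R indanone; the sense of induction is to be checked on the first run and the (S)-ligand used if it is opposite.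

**Route**

Step 1
Reactants: 1 3,5-dimethoxybenzaldehyde
Product: 2 2-bromo-3,5-dimethoxybenzaldehyde
Conditions: NBS (1.05 equiv), MeCN, 0 °C to rt
Reagents that add atoms: N-bromosuccinimide, O=C1CCC(=O)N1Br
Why: Electrophilic aromatic bromination should go to C2, which is ortho/para to the two methoxy groups and less hindered than C4 between them.

Step 2
Reactants: 2 2-bromo-3,5-dimethoxybenzaldehyde, 3 4,4,5,5-tetramethyl-2-(1-phenylethenyl)-1,3,2-dioxaborolane
Product: 4 3,5-dimethoxy-2-(1-phenylethenyl)benzaldehyde
Conditions: Pd(OAc)2 (2 mol%), SPhos (4 mol%), K3PO4, PhMe/H2O, 80 °C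
Reagents that add atoms: none
Why: Suzuki–Miyaura coupling with a bulky electron-rich biarylphosphine should cope with the di-ortho-substituted aryl bromide and the α-substituted alkenylboronate, and the aldehyde tolerates the phosphate base.

Step 3
Reactants: 4 3,5-dimethoxy-2-(1-phenylethenyl)benzaldehyde
Product: 5 (3R)-4,6-dimethoxy-3-phenylindan-1-one
Conditions: [Rh((R)-BINAP)]BF4 (5 mol%), acetone, 25–40 °C, argon
Reagents that add atoms: none
Why: In this rhodium-catalysed asymmetric intramolecular alkene hydroacylation, aldehyde C–H oxidative addition, hydride transfer to the internal alkene carbon and C–C reductive elimination from the six-membered acyl-alkyl rhodacycle should give the indanone, with the chiral bisphosphine choosing the alkene face in the hydrometalation and so setting C3 as R.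

Step 4
Reactants: 5 (3R)-4,6-dimethoxy-3-phenylindan-1-one
Product: 7 (4R)-5,7-dimethoxy-4-phenylchroman-2-one, via Criegee peroxy hemiketal 6 (not isolated)
Conditions: mCPBA (1.2 equiv), TFA (2 equiv), CH2Cl2, 0 °C to rt, dark; aq. Na2SO3
Reagents that add atoms: 3-chloroperoxybenzoic acid (mCPBA), OOC(=O)c1cccc(Cl)c1
Why: The peracid adds to the acid-activated C1 ketone of 5 to give the Criegee peroxy hemiketal 6, and the aryl carbon C7a then shifts from C1 to the adjacent peroxide oxygen as 3-chlorobenzoate leaves, which makes the C8a–O1 bond. The closest known reaction type is the Baeyer–Villiger oxidation of 1-indanones, 3-aryl examples included, to 3,4-dihydrocoumarins. The lactone ring is not closed by a cyclisation: the five-membered ketone ring grows to the six-membered ring O1–C2–C3–C4–C4a–C8a by a 1,2-shift that inserts one oxygen atom. No stereocentre is created; C3 of 5 takes no part in the migration and cannot be epimerised by enolisation, so it should become C4 of 7 with the R configuration intact. The step needs migration of the aryl carbon in preference to the C2 methylene; both methoxy groups are meta to C7a and give no resonance help, so the selectivity rests on the general aryl-over-primary-alkyl preference of 1-indanones under acid-promoted peracid conditions, where the migration transition state has more cationic character. The oxidant is held near one equivalent at low temperature because the product ring, now carrying three oxygens, is more easily oxidised than that of 5.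

Step 5
Reactants: 7 (4R)-5,7-dimethoxy-4-phenylchroman-2-one, 8 benzoyl chloride
Product: 9 (4R)-8-benzoyl-5,7-dimethoxy-4-phenylchroman-2-one
Conditions: AlCl3 (2.2 equiv), CH2Cl2, 0 °C; cold dil. HCl
Reagents that add atoms: none
Why: Friedel–Crafts acylation should favour C8, which is para to the 5-methoxy group, ortho to the 7-methoxy group and flanked by only one methoxyl, over C6 between two methoxyls; any material that loses the 7-O-methyl group under AlCl3 converges at 10 in the next step.

Step 6
Reactants: 9 (4R)-8-benzoyl-5,7-dimethoxy-4-phenylchroman-2-one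
Product: 10 (4R)-8-benzoyl-5,7-dihydroxy-4-phenylchroman-2-one
Conditions: BBr3 (5 equiv), CH2Cl2, −78 °C to rt; ice–water
Reagents that add atoms: none
Why: Lewis-acid ether cleavage with BBr3 should remove the 7-O-methyl group first through chelation to the ketone and the 5-O-methyl group on warming, while the aryl lactone and the non-enolisable C4 centre are left alone at or below room temperature.

Step 7
Reactants: 10 (4R)-8-benzoyl-5,7-dihydroxy-4-phenylchroman-2-one, 11 2-methylbut-3-yn-2-ol
Product: 13 (4R)-8-benzoyl-7-hydroxy-5-[(2-methylbut-3-yn-2-yl)oxy]-4-phenylchroman-2-one, via 2-methylbut-3-yn-2-yl trifluoroacetate 12 (not isolated)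
Conditions: 11, (CF3CO)2O, DBU, MeCN, −5 °C; then 10, DBU (1.1 equiv), CuCl2·2H2O (1 mol%), MeCN, −5 to 0 °C
Reagents that add atoms: trifluoroacetic anhydride, O=C(OC(=O)C(F)(F)F)C(F)(F)F (its CF3CO group is carried by intermediate 12 only, not by 13)
Why: In this copper-catalysed propargylic substitution of the tertiary propargyl trifluoroacetate, the 5-OH, which is para to the benzoyl group, more acidic and not hydrogen-bonded, should be alkylated while the 7-OH stays chelated to the ketone; an ether on either oxygen would in any case lead to the same C6 product.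

Step 8
Reactants: 13 (4R)-8-benzoyl-7-hydroxy-5-[(2-methylbut-3-yn-2-yl)oxy]-4-phenylchroman-2-one
Product: 14 (4R)-8-benzoyl-7-hydroxy-5-[(2-methylbut-3-en-2-yl)oxy]-4-phenylchroman-2-one
Conditions: H2 (1 atm), Lindlar catalyst, quinoline, EtOAc, rt
Reagents that add atoms: none
Why: Lindlar semi-hydrogenation should stop at the terminal alkene and leave the diaryl ketone, the lactone and the allylic aryl ether untouched.

Step 9
Reactants: 14 (4R)-8-benzoyl-7-hydroxy-5-[(2-methylbut-3-en-2-yl)oxy]-4-phenylchroman-2-one
Product: 16 (4R)-8-benzoyl-5,7-dihydroxy-6-(3-methylbut-2-enyl)-4-phenylchroman-2-one, via ortho-dienone 15 (not isolated)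
Conditions: PhMe, 110 °C, degassed, sealed tube
Reagents that add atoms: none
Why: In the aromatic Claisen rearrangement the [3,3]-shift should deliver the allyl terminus to C6, the only free ortho position (C4a is substituted and the para position C8 carries the benzoyl group), turning the 1,1-dimethylallyl unit into the 3-methylbut-2-enyl group before dienone 15 tautomerises to the phenol.

**Compound list**

1 | 3,5-dimethoxybenzaldehyde | COc1cc(C=O)cc(OC)c1 | starting material
2 | 2-bromo-3,5-dimethoxybenzaldehyde | COc1cc(C=O)c(Br)c(OC)c1 | intermediate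
3 | 4,4,5,5-tetramethyl-2-(1-phenylethenyl)-1,3,2-dioxaborolane | C=C(c1ccccc1)B1OC(C)(C)C(C)(C)O1 | starting material
4 | 3,5-dimethoxy-2-(1-phenylethenyl)benzaldehyde | COc1cc(C=O)c(C(=C)c2ccccc2)c(OC)c1 | intermediate
5 | (3R)-4,6-dimethoxy-3-phenylindan-1-one | COc1cc2c(c(OC)c1)[C@@H](c1ccccc1)CC2=O | intermediate
6 | (3R)-1-hydroxy-4,6-dimethoxy-3-phenylindan-1-yl 3-chloroperoxybenzoate (Criegee peroxy hemiketal, C1 epimers) | COc1cc2c(c(OC)c1)[C@@H](c1ccccc1)CC2(O)OOC(=O)c1cccc(Cl)c1 | intermediate
7 | (4R)-5,7-dimethoxy-4-phenylchroman-2-one | COc1cc2c(c(OC)c1)[C@@H](c1ccccc1)CC(=O)O2 | intermediate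
8 | benzoyl chloride | O=C(Cl)c1ccccc1 | starting material
9 | (4R)-8-benzoyl-5,7-dimethoxy-4-phenylchroman-2-one | COc1c(C(=O)c2ccccc2)c2c(c(OC)c1)[C@@H](c1ccccc1)CC(=O)O2 | intermediate
10 | (4R)-8-benzoyl-5,7-dihydroxy-4-phenylchroman-2-one | Oc1c(C(=O)c2ccccc2)c2c(c(O)c1)[C@@H](c1ccccc1)CC(=O)O2 | intermediate
11 | 2-methylbut-3-yn-2-ol | CC(C)(O)C#C | starting material
12 | 2-methylbut-3-yn-2-yl trifluoroacetate | C#CC(C)(C)OC(=O)C(F)(F)F | intermediate
13 | (4R)-8-benzoyl-7-hydroxy-5-[(2-methylbut-3-yn-2-yl)oxy]-4-phenylchroman-2-one | Oc1c(C(=O)c2ccccc2)c2c(c(OC(C)(C)C#C)c1)[C@@H](c1ccccc1)CC(=O)O2 | intermediate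
14 | (4R)-8-benzoyl-7-hydroxy-5-[(2-methylbut-3-en-2-yl)oxy]-4-phenylchroman-2-one | Oc1c(C(=O)c2ccccc2)c2c(c(OC(C)(C)C=C)c1)[C@@H](c1ccccc1)CC(=O)O2 | intermediate
15 | (4R)-8-benzoyl-7-hydroxy-6-(3-methylbut-2-enyl)-4-phenyl-3,4-dihydro-2H-chromene-2,5(6H)-dione (ortho-dienone, C6 epimers) | CC(C)=CCC1C(O)=C(C(=O)c2ccccc2)C2=C(C1=O)[C@@H](c1ccccc1)CC(=O)O2 | intermediate
16 | (4R)-8-benzoyl-5,7-dihydroxy-6-(3-methylbut-2-enyl)-4-phenylchroman-2-one | CC(C)=CCc1c(O)c(C(=O)c2ccccc2)c2c(c1O)[C@@H](c1ccccc1)CC(=O)O2 | target

**Step count**

Total steps: 9. Longest linear sequence: 9 steps, from 3,5-dimethoxybenzaldehyde 1.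

**Steps most likely to fail**

1. Step 4 (Baeyer–Villiger oxidation). The C2 methylene may migrate in place of the aryl carbon, because the two meta-methoxy groups do not assist aryl migration; this would give the isochromanone-type lactone. Excess peracid may also oxidise the electron-rich product ring. The fallback sets out from 5 and comes back at 7. α-Bromination of 5 at C2 (PhNMe3Br3, THF, 0 °C) should give (3R)-2-bromo-4,6-dimethoxy-3-phenylindan-1-one F1. Peracid oxidation of this α-bromo ketone (mCPBA, CH2Cl2, unbuffered) should be faster and proceed by aryl migration only, since a halogen-bearing carbon migrates poorly, to give (4R)-3-bromo-5,7-dimethoxy-4-phenylchroman-2-one F2. Reductive debromination (Zn, AcOH, rt) should then return 7. Base is avoided throughout, because loss of HBr from either bromide would form an indenone or a coumarin and erase the stereocentre.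

2. Step 5 (Friedel–Crafts benzoylation). The acylium ion may attack C6 between the two methoxyls, or the Lewis acid may open the aryl lactone. The fallback sets out from 7 and comes back at 9. Methanolysis of the lactone (MeOH, cat. NaOMe, 0 °C, AcOH quench) should give methyl (3R)-3-(2-hydroxy-4,6-dimethoxyphenyl)-3-phenylpropanoate F3, in which the former O1 is a free phenol. Boron-templated ortho-acylation of that phenol (BCl3, then 8, ClCH2CH2Cl, 0 to 60 °C) should deliver the benzoyl group from the aryloxyboron species only to the free position ortho to this oxygen, the future C8, to give methyl (3R)-3-(3-benzoyl-2-hydroxy-4,6-dimethoxyphenyl)-3-phenylpropanoate F4. Acid-catalysed relactonisation (TsOH, PhMe, heat) should then return 9. Loss of the methyl group next to the new ketone under BCl3 would be harmless, since step 6 removes it anyway.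

3. Step 3 (asymmetric hydroacylation). The acyl-rhodium hydride may decarbonylate before it inserts the alkene, which is twisted and shielded by the ortho-methoxy group, and the facial selectivity of the hydrometalation may be poor. The fallback sets out from 2 and comes back at 5. Palladium-catalysed annulation of 1-phenyl-2-(trimethylsilyl)acetylene onto 2 (Pd(OAc)2, Na2CO3, Bu4NCl, DMF, 100 °C) should give 4,6-dimethoxy-3-phenyl-2-(trimethylsilyl)-1H-inden-1-one F5, with the silyl group next to the carbonyl. Protodesilylation (TFA, CH2Cl2) should give 4,6-dimethoxy-3-phenyl-1H-inden-1-one F6. Corey–Bakshi–Shibata reduction, with the catalyst antipode chosen for the 1R alcohol, should give (1R)-4,6-dimethoxy-3-phenyl-1H-inden-1-ol F7. An amine-mediated suprafacial 1,3-hydrogen shift (DABCO, Et3N, THF, 60 °C) should carry the C1 hydrogen to the same face of C3 and give 5 after tautomerisation of the enol.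

**Further compounds**

F1 | step 4 | (3R)-2-bromo-4,6-dimethoxy-3-phenylindan-1-one (C2 epimers) | COc1cc2c(c(OC)c1)[C@@H](c1ccccc1)C(Br)C2=O
F2 | step 4 | (4R)-3-bromo-5,7-dimethoxy-4-phenylchroman-2-one (C3 epimers) | COc1cc2c(c(OC)c1)[C@@H](c1ccccc1)C(Br)C(=O)O2
F3 | step 5 | methyl (3R)-3-(2-hydroxy-4,6-dimethoxyphenyl)-3-phenylpropanoate | COc1cc(O)c(c(OC)c1)[C@@H](c1ccccc1)CC(=O)OC
F4 | step 5 | methyl (3R)-3-(3-benzoyl-2-hydroxy-4,6-dimethoxyphenyl)-3-phenylpropanoate | COc1c(C(=O)c2ccccc2)c(O)c(c(OC)c1)[C@@H](c1ccccc1)CC(=O)OC
F5 | step 3 | 4,6-dimethoxy-3-phenyl-2-(trimethylsilyl)-1H-inden-1-one | COc1cc2c(c(OC)c1)C(c1ccccc1)=C([Si](C)(C)C)C2=O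
F6 | step 3 | 4,6-dimethoxy-3-phenyl-1H-inden-1-one | COc1cc2c(c(OC)c1)C(c1ccccc1)=CC2=O
F7 | step 3 | (1R)-4,6-dimethoxy-3-phenyl-1H-inden-1-ol | COc1cc2c(c(OC)c1)C(c1ccccc1)=C[C@H]2O
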